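**Assumption:** 7-hydroxychromone (8), 4-bromo-2,6-dimethylanisole (1) and (R)-t-BuPyOX are purchased. The target C2 configuration is (S), the natural flavanone series.

## Retrosynthetic overview

1. The obvious chalcone / oxa-Michael route is avoided. The C2–aryl bond is cut instead: Pd(II)/(R)-t-BuPyOX enantioselective conjugate addition of arylboronic acid 7 to unprotected 7-hydroxychromone 8 sets C2 (S) in the last step.
2. Boronic acid 7 comes from aryl bromide 5 by Br/Li exchange and borylation.
3. Each prenyl group of 5 is assembled as ArCH2–CH=CMe2 from bis(benzyl bromide) 3 and isobutenyl Grignard 4, so no allyl transposition (reverse prenyl) is possible.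
4. Compound 3 comes from 4-bromo-2,6-dimethylanisole 1 by double Wohl–Ziegler bromination.
5. Ring order: no ring is formed. The benzopyranone is bought intact as 8 and the B-ring as 1. The route uses no protecting groups.

## Route

**Step 1**
Reactants: 1, 4-bromo-2,6-dimethylanisole (5-bromo-2-methoxy-1,3-dimethylbenzene); 2, N-bromosuccinimide
Product: 3, 5-bromo-1,3-bis(bromomethyl)-2-methoxybenzene
Conditions: NBS (2.1 equiv), AIBN (5 mol %), PhCF3, reflux, visible light; recrystallise
Reagents that add atoms: N-bromosuccinimide (2), O=C1CCC(=O)N1Br
Why: Wohl–Ziegler radical benzylic bromination; the ring positions ortho and para to OMe are blocked and the remaining ring C–H is deactivated, so bromination goes to the two methyl groups.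

**Step 2**
Reactants: 3, 5-bromo-1,3-bis(bromomethyl)-2-methoxybenzene; 4, (2-methylprop-1-en-1-yl)magnesium bromide
Product: 5, 5-bromo-2-methoxy-1,3-bis(3-methylbut-2-en-1-yl)benzene
Conditions: 4 (2.6 equiv, THF solution), CuI (10 mol %), THF, −30 → 0 °C
Reagents that add atoms: (2-methylprop-1-en-1-yl)magnesium bromide (4), CC(C)=C[Mg]Br
Why: Copper-catalysed sp3–sp2 cross-coupling (Kochi-type SN2 displacement of benzylic bromide by an alkenyl cuprate) builds each prenyl unit without regiochemical ambiguity; the aryl C–Br bond is inert to alkenyl Grignard/cuprate at ≤0 °C.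

**Step 3**
Reactants: 5, 5-bromo-2-methoxy-1,3-bis(3-methylbut-2-en-1-yl)benzene; 6, triisopropyl borate
Product: 7, [4-methoxy-3,5-bis(3-methylbut-2-en-1-yl)phenyl]boronic acid
Conditions: 6 (1.5 equiv) and 5 in THF/toluene, n-BuLi (1.1 equiv) added at −78 °C (in situ quench); then 1 M HCl, 0 °C
Reagents that add atoms: triisopropyl borate (6), CC(C)OB(OC(C)C)OC(C)C (boron); water, O (the two OH oxygens on hydrolysis)
Why: Bromine–lithium exchange at −78 °C is far faster than allylic/benzylic deprotonation, and the aryllithium is trapped as the borate as it forms; brief cold dilute acid hydrolysis does not affect the prenyl groups, which sit next to OMe and not a free OH.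

**Step 4 (key step)**
Reactants: 7, [4-methoxy-3,5-bis(3-methylbut-2-en-1-yl)phenyl]boronic acid (1.5 equiv); 8, 7-hydroxy-4H-chromen-4-one (1.0 equiv)
Product: 9, (2S)-7-hydroxy-2-[4-methoxy-3,5-bis(3-methylbut-2-en-1-yl)phenyl]chroman-4-one (abyssinone IV 4'-OMe ether)
Conditions: Pd(OCOCF3)2 (5 mol %), (R)-t-BuPyOX (6 mol %), NH4PF6 (30 mol %), H2O (5 equiv), ClCH2CH2Cl, 60 °C; ee upgraded by recrystallisation if needed
Reagents that add atoms: none (the new C3–H comes from water)
Why: Pd(II)-catalysed asymmetric conjugate addition of an arylboronic acid to a chromone, a known reaction type applied here to a new substrate pair: the cationic (PyOX)Pd–aryl adds across C2=C3 in the enantio-determining step and water protonates the Pd enolate, and because the (S)-ligand is known to give (R)-β-aryl ketones, which maps by analogy onto (R)-flavanone, the (R)-ligand is used to give (2S). The conditions are base-free, so the free 7-OH is tolerated and the product cannot racemise by retro-oxa-Michael ring opening. The trisubstituted prenyl alkenes are poor partners for insertion and should survive.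

## Compound list

1 | 4-bromo-2,6-dimethylanisole | COc1c(C)cc(Br)cc1C | starting material
2 | N-bromosuccinimide | O=C1CCC(=O)N1Br | starting material (reagent)
3 | 5-bromo-1,3-bis(bromomethyl)-2-methoxybenzene | COc1c(CBr)cc(Br)cc1CBr | intermediate
4 | (2-methylprop-1-en-1-yl)magnesium bromide | CC(C)=C[Mg]Br | starting material (reagent)
5 | 5-bromo-2-methoxy-1,3-bis(3-methylbut-2-en-1-yl)benzene | COc1c(CC=C(C)C)cc(Br)cc1CC=C(C)C | intermediate
6 | triisopropyl borate | CC(C)OB(OC(C)C)OC(C)C | starting material (reagent)
7 | [4-methoxy-3,5-bis(3-methylbut-2-en-1-yl)phenyl]boronic acid | COc1c(CC=C(C)C)cc(B(O)O)cc1CC=C(C)C | intermediate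
8 | 7-hydroxy-4H-chromen-4-one (7-hydroxychromone) | O=c1ccoc2cc(O)ccc12 | starting material
9 | (2S)-7-hydroxy-2-[4-methoxy-3,5-bis(3-methylbut-2-en-1-yl)phenyl]chroman-4-one | COc1c(CC=C(C)C)cc([C@@H]2CC(=O)c3ccc(O)cc3O2)cc1CC=C(C)C | target

## Summary

Total steps: 4. Longest linear sequence: 4 (1 → 3 → 5 → 7 → 9; 8 is purchased).

Three steps most likely to fail, with fallbacks:

1. **Step 4.** The electron-rich, unprotected 7-hydroxychromone may react slowly; flavone may form by β-hydride elimination; ee may be insufficient; and the sense of induction rests on analogy. The configuration should be confirmed by CD: (2S)-flavanones show a positive Cotton effect near 330 nm and a negative one near 290 nm.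
   Fallback: convert 5 to the aldehyde (n-BuLi, DMF), run a Claisen–Schmidt condensation with 2'-hydroxy-4'-(methoxymethoxy)acetophenone, then cyclise the chalcone by a cinchona-thiourea-catalysed enantioselective intramolecular oxa-Michael addition and remove the MOM group.

2. **Step 2.** The double benzylic coupling may stop at mono-coupling or give Wurtz-type oligomers.
   Fallback: install the prenyl groups by double Stille coupling of 2,6-dibromo-4-chloroanisole with tributyl(prenyl)stannane (Pd(PPh3)4, DMF), then Pd/XPhos borylation of the C–Cl bond with B2(OH)4 to reach 7.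

3. **Step 1.** Radical bromination may give a statistical mixture of under- and over-brominated products.
   Fallback: make 3 without a radical step from 4-bromo-2,6-bis(hydroxymethyl)phenol by O-methylation (MeI, K2CO3) and then PBr3.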